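**Strategy.** Perrottetin F is cut at the two aryl–CH2 bonds of the ethylene bridge that joins C1 of ring A (a 3-hydroxyphenyl ring) to C4 of ring B (the para-phenylene ring bearing the diaryl ether oxygen). Because both ends of this C2 unit sit on arene carbons, propiolic acid can serve as the bridge: its C–H end is arylated by 3-iodoanisole and, after loss of CO2, its other end by the ring B bromide, all in one flask. The bromide already contains rings B, C and D, i.e. the 4-bromophenyl ether of the fully methylated ring C–ring D bibenzyl, made in three steps. Hydrogenation and global demethylation finish the route.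

Key step: step 4

Remark: the target has no stereocentre, stereoaxis or configured double bond, so it is achiral and is made as the single compound drawn, without any stereocontrol.

Remark: all four phenols are carried as methyl ethers, which are inert to base, palladium and hydrogen and fall together in the last step. The benzylic Wittig salt 2 is a catalogue compound, so no step is spent on making it.

Step 1
Reactants: 1 3-hydroxy-4,5-dimethoxybenzaldehyde; 2 (3-methoxybenzyl)triphenylphosphonium chloride
Product: 4 2,3-dimethoxy-5-[2-(3-methoxyphenyl)ethenyl]phenol (E/Z mixture), via (3-methoxybenzylidene)triphenylphosphorane 3 (not isolated)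
Conditions: t-BuOK (2.5 equiv), THF, 0 °C to rt; aq. NH4Cl work-up
Reagents that add atoms: none
Why: Wittig olefination, in which the semi-stabilised benzylic ylide 3 adds to the formyl group of 1 while the phenol is held as its potassium phenoxide by the extra base (being meta to the aldehyde it does not deactivate it by conjugation); the alkene geometry is irrelevant because the double bond is saturated in step 2.

Step 2
Reactants: 4 2,3-dimethoxy-5-[2-(3-methoxyphenyl)ethenyl]phenol (E/Z mixture)
Product: 5 2,3-dimethoxy-5-[2-(3-methoxyphenyl)ethyl]phenol
Conditions: H2 (1 atm), 10% Pd/C, EtOAc, rt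
Reagents that add atoms: none
Why: Heterogeneous catalytic hydrogenation of a stilbene double bond over Pd/C is reliable at ambient pressure, leaves the phenol and methyl ethers untouched, and is placed before the O-arylation so that no C–Br bond is exposed to Pd/H2.

Step 3
Reactants: 5 2,3-dimethoxy-5-[2-(3-methoxyphenyl)ethyl]phenol; 6 4-bromophenylboronic acid
Product: 7 1-(4-bromophenoxy)-2,3-dimethoxy-5-[2-(3-methoxyphenyl)ethyl]benzene
Conditions: Cu(OAc)2 (1.5 equiv), pyridine (5 equiv), 4 Å MS, CH2Cl2, air, rt; 6 used in excess (2 equiv)
Reagents that add atoms: none
Why: Chan–Lam oxidative O-arylation, in which phenoxide and arylboronic acid are joined on copper by C–O reductive elimination from a Cu(III) aryl phenoxide at room temperature, conditions that do not touch the C–Br bond and that accept ortho-alkoxy phenols.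

Step 4
Reactants: 8 3-iodoanisole; 9 propiolic acid; 7 1-(4-bromophenoxy)-2,3-dimethoxy-5-[2-(3-methoxyphenyl)ethyl]benzene
Product: 11 1,2-dimethoxy-3-{4-[(3-methoxyphenyl)ethynyl]phenoxy}-5-[2-(3-methoxyphenyl)ethyl]benzene, via 3-(3-methoxyphenyl)propiolic acid 10 (not isolated)
Conditions: Pd(PPh3)2Cl2 (5 mol%), dppb (10 mol%), DBU (2.5 equiv), DMSO; 8 (1.2 equiv) + 9 (1.15 equiv), 25–30 °C; then 7 (1.0 equiv), 80–90 °C
Reagents that add atoms: none
Why: Pd(0) inserts into the C–I bond of 8 at ambient temperature and the DBU salt of propiolic acid is alkynylated at its terminal C–H (copper-free Sonogashira coupling), giving the arylpropiolate 10 with the carboxylate intact because decarboxylation has a higher thermal threshold. When 7 is then added and the flask is heated, Pd(0) inserts into its C–Br bond, the carboxylate of 10 binds to the arylpalladium(II) bromide and extrudes CO2 to an aryl(alkynyl)palladium species, and reductive elimination forms the second aryl–C(sp) bond of 11. The closest known reaction type is exactly this one-pot Sonogashira/decarboxylative alkynylation of propiolic acid with an aryl iodide followed by an aryl bromide, a known route to unsymmetrical diarylalkynes. No ring is closed and no stereocentre is formed. The selectivity required is the order of the two arylations, since scrambling gives symmetrical diarylalkynes; it is secured by the faster oxidative addition of C–I over C–Br, by the temperature step that separates C–H coupling from decarboxylation, by adding 7 only after 8 is consumed, and by a slight excess of 8 over 9 so that no free propiolic acid meets the bromide. The substrate offers nothing else to palladium or DBU, since its ethylene arm is saturated and its methyl ethers and diaryl ether are inert, and leaving out copper suppresses oxidative alkyne dimerisation and premature protodecarboxylation.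

Step 5
Reactants: 11 1,2-dimethoxy-3-{4-[(3-methoxyphenyl)ethynyl]phenoxy}-5-[2-(3-methoxyphenyl)ethyl]benzene
Product: 12 1,2-dimethoxy-3-{4-[2-(3-methoxyphenyl)ethyl]phenoxy}-5-[2-(3-methoxyphenyl)ethyl]benzene (perrottetin F tetramethyl ether)
Conditions: H2 (1 atm), 10% Pd/C, EtOAc/EtOH, rt
Reagents that add atoms: none
Why: Catalytic hydrogenation of a diarylalkyne over Pd/C should run through the cis-stilbene to the CH2–CH2 bridge, while the diaryl ether and the four methyl ethers resist hydrogenolysis under these mild conditions.

Step 6
Reactants: 12 1,2-dimethoxy-3-{4-[2-(3-methoxyphenyl)ethyl]phenoxy}-5-[2-(3-methoxyphenyl)ethyl]benzene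
Product: 13 perrottetin F, 3-{4-[2-(3-hydroxyphenyl)ethyl]phenoxy}-5-[2-(3-hydroxyphenyl)ethyl]benzene-1,2-diol
Conditions: BBr3 (8 equiv), CH2Cl2, −78 °C to rt; then H2O, work-up under argon
Reagents that add atoms: none
Why: Lewis acid ether cleavage, in which BBr3 complexes each methoxy oxygen and bromide attacks the methyl carbon (SN2), so only the four O–CH3 bonds break while the aryl–O–aryl bond, which has no sp3 carbon, survives and the aryl borates are hydrolysed to the phenols on work-up.

**Compound list**

1 | 3-hydroxy-4,5-dimethoxybenzaldehyde | COc1cc(C=O)cc(O)c1OC | starting material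
2 | (3-methoxybenzyl)triphenylphosphonium chloride | COc1cccc(C[P+](c2ccccc2)(c2ccccc2)c2ccccc2)c1.[Cl-] | starting material
3 | (3-methoxybenzylidene)triphenylphosphorane (ylide, not isolated) | COc1cccc(C=P(c2ccccc2)(c2ccccc2)c2ccccc2)c1 | intermediate
4 | 2,3-dimethoxy-5-[2-(3-methoxyphenyl)ethenyl]phenol, E/Z mixture (drawn without alkene geometry; both isomers are carried on) | COc1cccc(C=Cc2cc(O)c(OC)c(OC)c2)c1 | intermediate
5 | 2,3-dimethoxy-5-[2-(3-methoxyphenyl)ethyl]phenol | COc1cccc(CCc2cc(O)c(OC)c(OC)c2)c1 | intermediate
6 | 4-bromophenylboronic acid | OB(O)c1ccc(Br)cc1 | starting material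
7 | 1-(4-bromophenoxy)-2,3-dimethoxy-5-[2-(3-methoxyphenyl)ethyl]benzene | COc1cccc(CCc2cc(OC)c(OC)c(Oc3ccc(Br)cc3)c2)c1 | intermediate
8 | 3-iodoanisole | COc1cccc(I)c1 | starting material
9 | propiolic acid | C#CC(=O)O | starting material
10 | 3-(3-methoxyphenyl)propiolic acid (present as its DBU salt, not isolated) | COc1cccc(C#CC(=O)O)c1 | intermediate
11 | 1,2-dimethoxy-3-{4-[(3-methoxyphenyl)ethynyl]phenoxy}-5-[2-(3-methoxyphenyl)ethyl]benzene | COc1cccc(C#Cc2ccc(Oc3cc(CCc4cccc(OC)c4)cc(OC)c3OC)cc2)c1 | intermediate
12 | perrottetin F tetramethyl ether | COc1cccc(CCc2ccc(Oc3cc(CCc4cccc(OC)c4)cc(OC)c3OC)cc2)c1 | intermediate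
13 | perrottetin F (achiral) | Oc1cccc(CCc2ccc(Oc3cc(CCc4cccc(O)c4)cc(O)c3O)cc2)c1 | target

**Step count.** Total: 6 steps. Longest linear sequence: 6 steps (1 → 4 → 5 → 7 → 11 → 12 → 13).

**Steps most likely to fail**

Step 4. The order of the two arylations may break down: early decarboxylation of propiolate or of 10 would release terminal alkynes that react out of turn and give symmetrical diarylalkynes. Oxidative addition into the electron-rich C–Br bond of 7 may also be slow enough for protodecarboxylation of 10 to win. The fallback sets out from 7 and abandons the C2 linchpin in favour of an alkyne that already carries ring A. Compound 7 would be coupled with commercially available 3-ethynylanisole (COc1cccc(C#C)c1) in a conventional two-component Sonogashira reaction (Pd(PPh3)2Cl2, CuI, Et3N, DMF, 80 °C). Only one aryl–alkynyl bond is then made, so no ordering problem exists. The product should be 11, where the route is rejoined; no new compound arises (F0).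

Step 3. O-Arylation of the ortho-methoxy phenoxide may be slow, so that the boronic acid is lost to protodeboronation, oxidative homocoupling or hydroxylation before the ether forms, leaving conversion incomplete. The fallback sets out from 5 and replaces the oxidative Cu(II)/boronic acid coupling by an Ullmann-type Cu(I) coupling with an aryl iodide. Compound 5 would be heated with 1-bromo-4-iodobenzene (Brc1ccc(I)cc1), CuI, picolinic acid and K3PO4 in DMSO at 80–90 °C. Reaction at the C–I bond is expected to be much faster than at C–Br, so the product should be 7, where the route is rejoined; no new compound arises (F0).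

Step 1. Olefination may stall because the potassium phenoxide of 1 is poorly soluble and less electrophilic, or because the ylide is quenched by the phenol. The fallback sets out from 1 and masks the phenol first. Benzylation (BnBr, K2CO3, DMF, rt) should give 3-(benzyloxy)-4,5-dimethoxybenzaldehyde F1. Wittig reaction of F1 with ylide 3 (from 2, t-BuOK, THF) should give 1-(benzyloxy)-2,3-dimethoxy-5-[2-(3-methoxyphenyl)ethenyl]benzene F2 as an E/Z mixture. Hydrogenation over Pd/C (H2, EtOAc/EtOH) would then saturate the alkene and cleave the benzyl ether in the same operation, returning to the route at 5 at the cost of one extra step.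

**Further compounds**

F0 | step 4 | none | none
F0 | step 3 | none | none
F1 | step 1 | 3-(benzyloxy)-4,5-dimethoxybenzaldehyde | COc1cc(C=O)cc(OCc2ccccc2)c1OC
F2 | step 1 | 1-(benzyloxy)-2,3-dimethoxy-5-[2-(3-methoxyphenyl)ethenyl]benzene (E/Z mixture) | COc1cccc(C=Cc2cc(OCc3ccccc3)c(OC)c(OC)c2)c1
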